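(Readings and results are calculated from invented constants, noise included.)

Target is the species to follow, and it comes late: the birch run reads 2.6% at 1.04 d but 44.9% at 4.00 d.

| flask | substrate | partner | remark | time |
|---|---|---|---|---|
| birch | 0.30 M | 1 equiv | run made earlier |  |
| elm | 0.15 M | 1 equiv | run made earlier |  |
| beta | 0.30 M | 1.00 equiv | everything together in a closed stirred flask, run for 4.0 d | 4.0 d |
| delta | 0.30 M (fed, over 2.00 d) | 1.00 equiv | a stirred flask in which substrate is dosed at a steady rate over 2.00 d without added volume, worked up at 4.0 d | 4.0 d |
| alpha | 0.30 M | 1.00 equiv | one stirred flow tank at steady state, fed with the mixture as stated, mean residence time 4.0 d |  |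
| gamma | 0.30 M | 1.00 equiv (fed, over 2.00 d) | all but partner at the start; partner goes in evenly over 2.00 d, the run ends at 4.0 d | 4.0 d |

birch run (percent of the substrate charged): time / d: target / % = 0.208: 0; 0.625: 1.8; 1.04: 2.6; 1.67: 7.0; 2.50: 18.1; 3.00: 27.6; 4.00: 44.9

elm run (percent of the substrate charged): time / h: target / % = 1.00: 0; 3.00: 0.3; 5.00: 0; 8.00: 0.2; 12.0: 1.1; 15.0: 0.7; 20.0: 0.4

(readings scatter by 0.5 percentage points)

- percent here means substrate units held: one side product counts as two
- the stated concentrations are those of everything mixed, before any reaction; amounts are the same in each set-up
- what may be going on: substrate + target -> side product; substrate + partner + target -> 2 target; substrate + partner -> target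
- the feed brings no volume worth counting
- the earlier runs were made in a closed, stirred flask

- the set-up with the highest amount of target at the outlet or at the end, in percent of the substrate put in ("none" if the first two lie within 2 percentage points) (beta / delta / alpha / gamma / none)
- amount of target at the outlet or at the end, in percent of the substrate put in, beta
- amount of target at the outlet or at the end, in percent of the substrate put in, delta
- amount of target at the outlet or at the end, in percent of the substrate put in, alpha
- amount of target at the outlet or at the end, in percent of the substrate put in, gamma

*What kind of curve is birch?* Autocatalysis. In the candidate step substrate + partner + target -> 2 target, target breeds target, pseudo-first-order in [target] while [substrate] and [partner] stand near their charge.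

*What do you count?* Doublings. Birch climbs from 7.0% at 1.67 d to 18.1% at 2.50 d. That gives 0.606 d, the doubling time of target, meaning the time in which target doubles over that stretch of birch, with [substrate] and [partner] already somewhat below their charge. It is a reading and carries the scatter.

*Where does it bear hardest?* On the tank, alpha. In one residence time of 4.0 d, target at that pace could grow by 4.58 e-foldings, while washout removes one. Because 4.58 is more than one, a trace of target from the slow step outgrows washout, so the tank lights although its feed holds no target.

*Where does it stop?* Growth falls with [substrate][partner], and with equal charges and a small side reaction the two fall together. My estimate sets the steady state where the e-foldings, multiplied by the square of the substrate fraction, equal one. My reckoning puts substrate left at 46.7%, which leaves 53.3% for target and side product.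

*But birch gives no reading of side product. Isn't that the weak spot?* It is. On my estimate alpha would have to hold 8.4 percentage points as side product to sink to the 44.9% of birch, and beta repeats birch. I commit to alpha.

The forecast differs and names beta: beta 45%, delta 31%, alpha 41% (range 31% to 56%), gamma 30%. Of alpha it says “the tank sits in the ignited state”.

    substrate + target → side product (k = 0.00767 /M/h)
    substrate + partner + target → 2 target (k = 0.631 /M²/h)
    substrate + partner → target (k = 0.00195 /M/h)

Alpha gives 48.8% at the outlet, above beta at 44.4%, delta at 26.9% and gamma at 26.7%, so the best set-up is alpha. Its outlet holds 42.1% substrate, against the reckoned 46.7%. Gamma, with partner dosed over 2.00 d, holds 2.73% target at the end of the feed. Counted at the birch reading of 0.606 d, the 2.00 d that remain are 3.30 doubling times, a reckoned 26.9% of target. Over those days the substrate in gamma falls from 97.1% to 70.9%. Gamma ends with 26.7% target at 4.00 d.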